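**Strategy.** The cyclohexane ring is assembled around its quaternary carbon (methyl and acyl, the acyl carried as a nitrile), the neighbouring ring CH (oxobutyl arm) and the gem-dimethyl carbon beyond it. In one flask lithiated propionitrile adds to a vinylphosphonium salt, the resulting ylide olefinates an acyclic aldehyde–enoate (joining the ring CH2 next to the gem-dimethyl carbon to the middle CH2), and a nitrile-anion Michael cyclisation then bonds the quaternary carbon to the ring CH. The precursor is an open-chain 8-phenylmenthyl 4,4-dimethyl-5-oxopent-2-enoate: the auxiliary fixes the CH centre, the slim cyano group the cis relation of acyl and arm. Chromium-mediated union with a citronellic-acid-derived glyceride iodide and one hydrogenation finish.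

Key step: step 3

Remark (assumption on the chemistry): the 8-phenylmenthyl enoate is taken to react in its s-trans conformation on the β-face not stacked by the phenyl ring, the sense recalled for carbon-nucleophile additions to its crotonate; the auxiliary enantiomer is chosen so that this face corresponds to the configuration drawn.

Step 1
Reactants: 1 8-phenylmenthol (enantiomer giving the 1S,6R ring of 10); 2 propiolic acid
Product: 3 5-methyl-2-(2-phenylpropan-2-yl)cyclohexyl prop-2-ynoate (8-phenylmenthyl propiolate)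
Conditions: p-TsOH·H2O (cat.), toluene, reflux, Dean–Stark trap
Reagents that add atoms: none
Why: Acid-catalysed (Fischer) esterification driven by azeotropic removal of water; the carbinol C–O bond is not broken, so the three stereocentres of the auxiliary are retained.

Step 2
Reactants: 3 8-phenylmenthyl propiolate; 4 4-(2-methylprop-1-en-1-yl)morpholine
Product: 5 8-phenylmenthyl (2E)-4,4-dimethyl-5-oxopent-2-enoate
Conditions: MeCN, 60 °C; then AcOH, NaOAc, H2O, rt
Reagents that add atoms: water, O
Why: Stork enamine conjugate addition to the ynoate gives an iminium ion whose α-carbon is quaternary, so hydrolysis should release the non-enolisable aldehyde, and the E-enoate is the thermodynamically preferred geometry.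

Step 3
Reactants: 6 propionitrile; 7 vinyltriphenylphosphonium bromide; 5 8-phenylmenthyl (2E)-4,4-dimethyl-5-oxopent-2-enoate
Product: 10 8-phenylmenthyl 2-[(1S,6R)-6-cyano-2,2,6-trimethylcyclohex-3-en-1-yl]acetate, via ylide 8 (not isolated), via Z-diene ester 9 (not isolated)
Conditions: 6, LiN(iPr)2 (1.0 equiv), THF, –78 °C; add 7, –78 → –20 °C; DMPU, then 5, –78 °C → rt; LiN(iPr)2 (1.1 equiv), –78 → –40 °C; aq. NH4Cl
Reagents that add atoms: none
Why: Lithiated propionitrile adds to the vinylphosphonium salt (Schweizer-type conjugate addition) to give ylide 8, whose Z-selective Wittig reaction with the hindered, non-enolisable aldehyde of 5 makes the C=C bond between the two future ring CH2 carbons remote from the nitrile; a second equivalent of base then deprotonates the α-cyano CH of 9 and the planar nitrile anion, into which both epimers of 9 converge, closes the ring by intramolecular Michael addition to the enoate (closest known types: three-component vinylphosphonium/Wittig coupling and nitrile-anion Michael cyclisation). The ring closes in the 6-exo-trig mode, which is possible only from the Z-alkene. The ring CH stereocentre is set by the 8-phenylmenthyl ester, whose phenyl ring covers one face of the s-trans enoate so that the carbanion enters on the other β-face. The quaternary centre is set by the chair-like transition state in which the acceptor arm is pseudo-equatorial and the rod-like cyano (ketenimine) unit rather than the methyl group takes the crowded pseudo-axial site wedged between the gem-dimethyl carbon and the arm, which places cyano cis to the acetate arm. The step needs aldehyde-over-enoate chemoselectivity of the ylide (secured by the tert-alkyl-shielded β-carbon and low temperature) and clean α-cyano deprotonation (secured because the quaternary carbon leaves the enoate without γ-hydrogens).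

Step 4
Reactants: 10 8-phenylmenthyl 2-[(1S,6R)-6-cyano-2,2,6-trimethylcyclohex-3-en-1-yl]acetate
Product: 11 (1R,6S)-1,5,5-trimethyl-6-(2-oxoethyl)cyclohex-3-ene-1-carbaldehyde
Conditions: iBu2AlH (2.4 equiv), toluene, –78 → –40 °C; MeOH, then aq. KNaC4H4O6 and dilute AcOH
Reagents that add atoms: water, O
Why: iBu2AlH reduces the nitrile to the N-aluminio aldimine and the hindered ester to its tetrahedral aluminium hemiacetal, both of which give aldehydes only on hydrolytic work-up (partial reduction); the auxiliary is released, and neither ring stereocentre can epimerise (one is quaternary, the other is β to its aldehyde).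

Step 5
Reactants: 11 (1R,6S)-1,5,5-trimethyl-6-(2-oxoethyl)cyclohex-3-ene-1-carbaldehyde
Product: 12 (1R,6S)-6-(3-methoxybut-2-en-1-yl)-1,5,5-trimethylcyclohex-3-ene-1-carbaldehyde (E/Z mixture at the enol ether)
Conditions: MeOCH(CH3)PPh3Cl, KN(SiMe3)2, THF, –78 °C; then 11 (1.0 equiv), –78 → –20 °C
Reagents that add atoms: (1-methoxyethyl)triphenylphosphonium chloride, COC(C)[P+](c1ccccc1)(c1ccccc1)c1ccccc1.[Cl-]
Why: Wittig olefination with the α-methoxyethylidene ylide should occur at the unhindered CH2–CHO group, the ring aldehyde on the quaternary carbon reacting far more slowly; the enol ether is a masked methyl ketone and no stereocentre is touched.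

Step 6
Reactants: 13 2-O-benzylglycerol
Product: 14 (S)-3-acetoxy-2-(benzyloxy)propan-1-ol
Conditions: lipase PS (Burkholderia cepacia), vinyl acetate, t-BuOMe, 25 °C
Reagents that add atoms: vinyl acetate, CC(=O)OC=C
Why: Lipase-catalysed irreversible transesterification (enzymatic desymmetrisation) acetylates one of the two enantiotopic CH2OH groups of the prochiral diol and thereby sets the glycerol stereocentre.

Step 7
Reactants: 15 (R)-citronellic acid; 14 (S)-3-acetoxy-2-(benzyloxy)propan-1-ol
Product: 16 (2R)-3-acetoxy-2-(benzyloxy)propyl (3R)-3,7-dimethyloct-6-enoate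
Conditions: EDC·HCl, DMAP (cat.), CH2Cl2, 0 °C → rt
Reagents that add atoms: none
Why: Carbodiimide/DMAP (Steglich) esterification of the free primary alcohol; no stereocentre is touched (the descriptor at the glycerol carbon changes only because the substituent priorities change).

Step 8
Reactants: 16 (2R)-3-acetoxy-2-(benzyloxy)propyl (3R)-3,7-dimethyloct-6-enoate
Product: 18 (4R)-6-[(2R)-3-acetoxy-2-(benzyloxy)propoxy]-4-methyl-6-oxohexanoic acid, via aldehyde ester 17 (not isolated)
Conditions: K2OsO4·2H2O (cat.), NaIO4, 2,6-lutidine, dioxane/H2O, rt; then NaClO2, NaH2PO4, 2-methyl-2-butene, t-BuOH/H2O, rt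
Reagents that add atoms: sodium periodate, [Na+].[O-][I](=O)(=O)=O; sodium chlorite, [Na+].[O-]Cl=O
Why: Lemieux–Johnson cleavage of the trisubstituted alkene to the aldehyde followed by Pinnick oxidation to the acid; benzyl ether, acetate and ester are inert and the methyl-bearing stereocentre is remote from the reacting carbon.

Step 9
Reactants: 18 (4R)-6-[(2R)-3-acetoxy-2-(benzyloxy)propoxy]-4-methyl-6-oxohexanoic acid
Product: 19 (2R)-3-acetoxy-2-(benzyloxy)propyl (3S)-5-iodo-3-methylpentanoate
Conditions: PhI(OAc)2, I2, CH2Cl2/cyclohexane, hν (tungsten lamp), reflux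
Reagents that add atoms: iodine, [I][I]
Why: Suárez iododecarboxylation (acyl hypoiodite, radical loss of CO2, iodine transfer) shortens the chain by one carbon to the primary iodide; the stereocentre is untouched and its descriptor changes only through the priority of iodine.

Step 10
Reactants: 12 (1R,6S)-6-(3-methoxybut-2-en-1-yl)-1,5,5-trimethylcyclohex-3-ene-1-carbaldehyde; 19 (2R)-3-acetoxy-2-(benzyloxy)propyl (3S)-5-iodo-3-methylpentanoate
Product: 20 (2R)-3-acetoxy-2-(benzyloxy)propyl (3R)-6-hydroxy-6-[(1R,6S)-6-(3-methoxybut-2-en-1-yl)-1,5,5-trimethylcyclohex-3-en-1-yl]-3-methylhexanoate (both carbinol epimers)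
Conditions: CrCl2 (4 equiv), Co(C32H16N8) (cobalt phthalocyanine, cat.), DMF, rt; aq. NH4Cl
Reagents that add atoms: none
Why: Takai–Utimoto alkylation: the alkylchromium reagent formed from the primary iodide under cobalt catalysis adds to the aldehyde (Nozaki–Hiyama-type addition) and should leave esters, benzyl ether and enol ether untouched; the new carbinol centre is formed without control and is removed by oxidation in the next step.

Step 11
Reactants: 20 (2R)-3-acetoxy-2-(benzyloxy)propyl (3R)-6-hydroxy-6-[(1R,6S)-6-(3-methoxybut-2-en-1-yl)-1,5,5-trimethylcyclohex-3-en-1-yl]-3-methylhexanoate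
Product: 22 (2R)-3-acetoxy-2-(benzyloxy)propyl (3R)-3-methyl-6-oxo-6-[(1R,6S)-1,5,5-trimethyl-6-(3-oxobutyl)cyclohex-3-en-1-yl]hexanoate, via enol ether ketone 21 (not isolated)
Conditions: Dess–Martin periodinane, NaHCO3, CH2Cl2, 0 °C → rt; then 1 M HCl, THF, rt
Reagents that add atoms: water, O
Why: Dess–Martin oxidation turns the hindered secondary alcohol into the ketone and dilute acid hydrolyses the methyl enol ether to the methyl ketone; the quaternary carbon and the ring CH (β and γ to the two ketones) cannot epimerise.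

Step 12
Reactants: 22 (2R)-3-acetoxy-2-(benzyloxy)propyl (3R)-3-methyl-6-oxo-6-[(1R,6S)-1,5,5-trimethyl-6-(3-oxobutyl)cyclohex-3-en-1-yl]hexanoate
Product: 23 (2R)-3-acetoxy-2-hydroxypropyl (3R)-3-methyl-6-oxo-6-[(1R,2S)-1,3,3-trimethyl-2-(3-oxobutyl)cyclohexyl]hexanoate (target)
Conditions: H2 (1 atm), Pd/C (10 wt% Pd), EtOAc, rt
Reagents that add atoms: none
Why: Heterogeneous hydrogenation saturates the ring alkene and removes the benzyl ether by hydrogenolysis in one operation; ketones and esters are inert, and the neutral medium should avoid acyl migration to the freed secondary hydroxyl.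

**Compound list**

1 | 8-phenylmenthol, 5-methyl-2-(2-phenylpropan-2-yl)cyclohexan-1-ol (one enantiomer; the SMILES of 1, 3, 5, 9 and 10 omit the stereocentres of the auxiliary) | CC(C)(c1ccccc1)C1CCC(C)CC1O | starting material
2 | propiolic acid | C#CC(=O)O | starting material
3 | 8-phenylmenthyl prop-2-ynoate | CC(C)(c1ccccc1)C1CCC(C)CC1OC(=O)C#C | intermediate
4 | 4-(2-methylprop-1-en-1-yl)morpholine | CC(C)=CN1CCOCC1 | starting material
5 | 8-phenylmenthyl (2E)-4,4-dimethyl-5-oxopent-2-enoate | CC(C)(c1ccccc1)C1CCC(C)CC1OC(=O)/C=C/C(C)(C)C=O | intermediate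
6 | propionitrile | CCC#N | starting material
7 | vinyltriphenylphosphonium bromide | C=C[P+](c1ccccc1)(c1ccccc1)c1ccccc1.[Br-] | starting material
8 | (3-cyanobutylidene)triphenylphosphorane (racemic) | CC(CC=P(c1ccccc1)(c1ccccc1)c1ccccc1)C#N | intermediate
9 | 8-phenylmenthyl (2E,5Z)-8-cyano-4,4-dimethylnona-2,5-dienoate (both epimers at C-8) | CC(C)(c1ccccc1)C1CCC(C)CC1OC(=O)/C=C/C(C)(C)/C=C\CC(C)C#N | intermediate
10 | 8-phenylmenthyl 2-[(1S,6R)-6-cyano-2,2,6-trimethylcyclohex-3-en-1-yl]acetate | CC(C)(c1ccccc1)C1CCC(C)CC1OC(=O)C[C@H]2C(C)(C)C=CC[C@@]2(C)C#N | intermediate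
11 | (1R,6S)-1,5,5-trimethyl-6-(2-oxoethyl)cyclohex-3-ene-1-carbaldehyde | O=CC[C@H]1C(C)(C)C=CC[C@@]1(C)C=O | intermediate
12 | (1R,6S)-6-(3-methoxybut-2-en-1-yl)-1,5,5-trimethylcyclohex-3-ene-1-carbaldehyde | COC(C)=CC[C@H]1C(C)(C)C=CC[C@@]1(C)C=O | intermediate
13 | 2-O-benzylglycerol, 2-(benzyloxy)propane-1,3-diol | OCC(CO)OCc1ccccc1 | starting material
14 | (S)-3-acetoxy-2-(benzyloxy)propan-1-ol | OC[C@H](OCc1ccccc1)COC(C)=O | intermediate
15 | (R)-citronellic acid, (3R)-3,7-dimethyloct-6-enoic acid | CC(C)=CCC[C@@H](C)CC(=O)O | starting material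
16 | (2R)-3-acetoxy-2-(benzyloxy)propyl (3R)-3,7-dimethyloct-6-enoate | CC(C)=CCC[C@@H](C)CC(=O)OC[C@H](OCc1ccccc1)COC(C)=O | intermediate
17 | (2R)-3-acetoxy-2-(benzyloxy)propyl (3R)-3-methyl-6-oxohexanoate | O=CCC[C@@H](C)CC(=O)OC[C@H](OCc1ccccc1)COC(C)=O | intermediate
18 | (4R)-6-[(2R)-3-acetoxy-2-(benzyloxy)propoxy]-4-methyl-6-oxohexanoic acid | OC(=O)CC[C@@H](C)CC(=O)OC[C@H](OCc1ccccc1)COC(C)=O | intermediate
19 | (2R)-3-acetoxy-2-(benzyloxy)propyl (3S)-5-iodo-3-methylpentanoate | ICC[C@@H](C)CC(=O)OC[C@H](OCc1ccccc1)COC(C)=O | intermediate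
20 | (2R)-3-acetoxy-2-(benzyloxy)propyl (3R)-6-hydroxy-6-[(1R,6S)-6-(3-methoxybut-2-en-1-yl)-1,5,5-trimethylcyclohex-3-en-1-yl]-3-methylhexanoate | COC(C)=CC[C@H]1C(C)(C)C=CC[C@@]1(C)C(O)CC[C@@H](C)CC(=O)OC[C@H](OCc1ccccc1)COC(C)=O | intermediate
21 | (2R)-3-acetoxy-2-(benzyloxy)propyl (3R)-6-[(1R,6S)-6-(3-methoxybut-2-en-1-yl)-1,5,5-trimethylcyclohex-3-en-1-yl]-3-methyl-6-oxohexanoate | COC(C)=CC[C@H]1C(C)(C)C=CC[C@@]1(C)C(=O)CC[C@@H](C)CC(=O)OC[C@H](OCc1ccccc1)COC(C)=O | intermediate
22 | (2R)-3-acetoxy-2-(benzyloxy)propyl (3R)-3-methyl-6-oxo-6-[(1R,6S)-1,5,5-trimethyl-6-(3-oxobutyl)cyclohex-3-en-1-yl]hexanoate | CC(=O)CC[C@H]1C(C)(C)C=CC[C@@]1(C)C(=O)CC[C@@H](C)CC(=O)OC[C@H](OCc1ccccc1)COC(C)=O | intermediate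
23 | (2R)-3-acetoxy-2-hydroxypropyl (3R)-3-methyl-6-oxo-6-[(1R,2S)-1,3,3-trimethyl-2-(3-oxobutyl)cyclohexyl]hexanoate | CC(=O)CC[C@H]1C(C)(C)CCC[C@@]1(C)C(=O)CC[C@@H](C)CC(=O)OC[C@H](O)COC(C)=O | target

**Step count.** Total: 12 steps. Longest linear sequence: 8 steps (steps 1–5 and 10–12).

**Steps most likely to fail**

1. Step 3. The ylide may be lost by addition to still unreacted vinylphosphonium salt, lithium salts may erode the Z-selectivity, and facial control by the auxiliary may be incomplete. The fallback sets out from 5 and returns at 10, and makes the ylide precursor separately. Radical anti-Markovnikov addition of HBr (dibenzoyl peroxide, hexane) to commercial 2-methylbut-3-enenitrile should give 4-bromo-2-methylbutanenitrile F1. PPh3 in refluxing MeCN then gives (3-cyanobutyl)triphenylphosphonium bromide F2. A salt-free Wittig reaction of F2 (KN(SiMe3)2, THF, –78 °C) with 5 gives diene 9, which is isolated and freed from its E isomer. Cyclisation in a separate operation (LiN(iPr)2, THF, –78 °C) leads to 10.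

2. Step 4. The ester-derived hemiacetal may be over-reduced to the alcohol before the hindered nitrile has reacted, with lactol formation onto the neighbouring cis aldehyde; the two aldehydes may also be poorly discriminated in step 5. The fallback sets out from 10 and returns at 12, and differentiates the two carbons by oxidation state instead of by hindrance. LiBH4 (THF, one equivalent of MeOH, 50 °C) reduces only the ester and gives (1R,6S)-6-(2-hydroxyethyl)-1,5,5-trimethylcyclohex-3-ene-1-carbonitrile F3 with recovery of the auxiliary. Dess–Martin oxidation gives (1R,6S)-1,5,5-trimethyl-6-(2-oxoethyl)cyclohex-3-ene-1-carbonitrile F4. Wittig reaction with the α-methoxyethylidene ylide gives (1R,6S)-6-(3-methoxybut-2-en-1-yl)-1,5,5-trimethylcyclohex-3-ene-1-carbonitrile F5. iBu2AlH then reduces the nitrile, the only reducible group left, to aldehyde 12.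

3. Step 10. The alkylchromium reagent may be protonated or homocoupled faster than it adds to the neopentyl-type aldehyde. The fallback sets out from 12 and returns at 22, and makes the ketone by acylation instead of addition–oxidation. Hydrolysis of 12 (1 M HCl, THF) gives (1R,6S)-1,5,5-trimethyl-6-(3-oxobutyl)cyclohex-3-ene-1-carbaldehyde F6. Pinnick oxidation (NaClO2, NaH2PO4, 2-methyl-2-butene) gives (1R,6S)-1,5,5-trimethyl-6-(3-oxobutyl)cyclohex-3-ene-1-carboxylic acid F7. Oxalyl chloride with catalytic DMF gives (1R,6S)-1,5,5-trimethyl-6-(3-oxobutyl)cyclohex-3-ene-1-carbonyl chloride F8. Zinc insertion into 19 (Zn dust, LiCl, THF) gives [(3S)-5-{[(2R)-3-acetoxy-2-(benzyloxy)propyl]oxy}-3-methyl-5-oxopentyl]zinc iodide F9. Negishi acylation of F8 with F9 (Pd(PPh3)4, THF) gives diketone 22.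

**Further compounds**

F1 | step 3 | 4-bromo-2-methylbutanenitrile | CC(CCBr)C#N
F2 | step 3 | (3-cyanobutyl)triphenylphosphonium bromide | CC(CC[P+](c1ccccc1)(c1ccccc1)c1ccccc1)C#N.[Br-]
F3 | step 4 | (1R,6S)-6-(2-hydroxyethyl)-1,5,5-trimethylcyclohex-3-ene-1-carbonitrile | OCC[C@H]1C(C)(C)C=CC[C@@]1(C)C#N
F4 | step 4 | (1R,6S)-1,5,5-trimethyl-6-(2-oxoethyl)cyclohex-3-ene-1-carbonitrile | O=CC[C@H]1C(C)(C)C=CC[C@@]1(C)C#N
F5 | step 4 | (1R,6S)-6-(3-methoxybut-2-en-1-yl)-1,5,5-trimethylcyclohex-3-ene-1-carbonitrile | COC(C)=CC[C@H]1C(C)(C)C=CC[C@@]1(C)C#N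
F6 | step 10 | (1R,6S)-1,5,5-trimethyl-6-(3-oxobutyl)cyclohex-3-ene-1-carbaldehyde | CC(=O)CC[C@H]1C(C)(C)C=CC[C@@]1(C)C=O
F7 | step 10 | (1R,6S)-1,5,5-trimethyl-6-(3-oxobutyl)cyclohex-3-ene-1-carboxylic acid | CC(=O)CC[C@H]1C(C)(C)C=CC[C@@]1(C)C(O)=O
F8 | step 10 | (1R,6S)-1,5,5-trimethyl-6-(3-oxobutyl)cyclohex-3-ene-1-carbonyl chloride | CC(=O)CC[C@H]1C(C)(C)C=CC[C@@]1(C)C(Cl)=O
F9 | step 10 | [(3S)-5-{[(2R)-3-acetoxy-2-(benzyloxy)propyl]oxy}-3-methyl-5-oxopentyl]zinc iodide | I[Zn]CC[C@@H](C)CC(=O)OC[C@H](OCc1ccccc1)COC(C)=O
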